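**Strategy**

The seven-membered ring is assembled as a (4+3) annulation. Three atoms (C-9, C-9a, C-4a; benzo[7]annulene numbering) come from 3,4,5-trimethoxybenzaldehyde: its carbonyl carbon, ipso carbon and one of its two equivalent ortho carbons. Four atoms (C-8, C-7, C-6, C-5) come from a chiral terminal alkyne that ends in a 2,6-dimethoxyphenol, whose para carbon is C-5. In one flask, nickel-catalysed reductive coupling of aldehyde and alkyne makes the C-8–C-9 bond and the (9R) carbinol, then PhI(OAc)2 closes the C-4a–C-5 bond by dearomatising para coupling. The step exploits the electrophilic carbonyl carbon next to the nucleophilic ortho carbon of ring A and the symmetric phenol ring B, which makes the spiro carbon non-stereogenic.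

Key step: step 4

Assumption: the ligand antipodes that furnish the (R) centres in steps 2 and 4 are the ones used; ring A is the trimethoxybenzene ring, ring B the phenol/dienone ring, and atoms carry the numbering of the spiro[benzo[7]annulene-5,1'-cyclohexadienone] skeleton (C-5 spiro, C-7 and C-8 methyl-bearing, C-9 carbinol).

**Route**

Step 1
Reactants: 1 4-hydroxy-3,5-dimethoxybenzaldehyde (syringaldehyde); 2 ethyl 2-(triphenylphosphoranylidene)propanoate
Product: 3 ethyl (2E)-3-(4-hydroxy-3,5-dimethoxyphenyl)-2-methylprop-2-enoate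
Conditions: toluene, 90 °C
Reagents that add atoms: none
Why: Wittig olefination with the ester-stabilised ylide should give the (E)-trisubstituted enoate and tolerate the free phenol; no stereocentre is formed.

Step 2
Reactants: 3 ethyl (2E)-3-(4-hydroxy-3,5-dimethoxyphenyl)-2-methylprop-2-enoate
Product: 4 ethyl (2R)-3-(4-hydroxy-3,5-dimethoxyphenyl)-2-methylpropanoate
Conditions: H2 (50 bar), [Ir(cod){t-Bu-PHOX}]B[C6H3-3,5-(CF3)2]4 (1 mol %, using the ligand enantiomer that gives the (2R) product), CH2Cl2, rt
Reagents that add atoms: none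
Why: Iridium–P,N-catalysed asymmetric hydrogenation of the trisubstituted α-methylcinnamate should add H2 to one enantioface and set the (2R) methyl-bearing centre (later C-7) under catalyst control.

Step 3
Reactants: 4 ethyl (2R)-3-(4-hydroxy-3,5-dimethoxyphenyl)-2-methylpropanoate
Product: 6 4-[(2R)-2-methylbut-3-yn-1-yl]-2,6-dimethoxyphenol, via aldehyde 5 (not isolated)
Conditions: i-Bu2AlH (2.3 equiv), CH2Cl2, −78 °C; then MeOH, K2CO3, dimethyl (1-diazo-2-oxopropyl)phosphonate, −78 °C to rt
Reagents that add atoms: dimethyl (1-diazo-2-oxopropyl)phosphonate, CC(=O)C(=[N+]=[N-])P(=O)(OC)OC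
Why: Partial ester reduction by i-Bu2AlH gives an aluminium hemiacetal that releases aldehyde 5 on methanolysis, and the Ohira–Bestmann variant of the Seyferth–Gilbert homologation converts it in the same flask into the terminal alkyne, the mild carbonate base being expected to leave the existing α-stereocentre untouched.

Step 4
Reactants: 6 4-[(2R)-2-methylbut-3-yn-1-yl]-2,6-dimethoxyphenol; 7 3,4,5-trimethoxybenzaldehyde
Product: 10 (7R,9R)-2,3,3',4,5'-pentamethoxy-7-methyl-8-methylidene-9-(triethylsilyloxy)-6,7,8,9-tetrahydrospiro[benzo[7]annulene-5,1'-cyclohexa-2',5'-dien]-4'-one, via aryl trimethylsilyl ether 8 (not isolated), via acyclic bis-silyl ether 9 (not isolated)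
Conditions: N,O-bis(trimethylsilyl)acetamide, THF, rt; then 7 (1.2 equiv), Et3SiH (2 equiv), Ni(cod)2 (10 mol %), trans-1,3-bis[2,6-di(pentan-3-yl)phenyl]-4,5-diphenylimidazolinium tetrafluoroborate (12 mol %, the enantiomer that delivers the (9R) centre), KOt-Bu (12 mol %), THF, rt; then CF3CH2OH (0.01 M), PhI(OAc)2 (2.5 equiv), −20 °C
Reagents that add atoms: triethylsilane, CC[SiH](CC)CC
Why: N,O-bis(trimethylsilyl)acetamide caps the phenol as 8, and zerovalent nickel bearing the bulky chiral N-heterocyclic carbene then joins alkyne and aldehyde by oxidative cyclisation to an oxanickelacyclopentene that Et3SiH opens by σ-bond metathesis and C–H reductive elimination, giving the O-silylated allylic alcohol 9 (nickel-catalysed aldehyde–alkyne reductive coupling). The large ligand keeps the substituted alkyne carbon away from nickel, so the C-8–C-9 bond forms at the internal carbon, and its C2-symmetric backbone selects the aldehyde face and thereby sets the new (9R) centre, with the (7R) centre as a spectator. In the same flask PhI(OAc)2 in CF3CH2OH exchanges the Me3Si group on the phenol oxygen for trivalent iodine and releases the phenoxonium ion of ring B, whose para carbon is attacked by an ortho carbon of ring A (ortho and para to methoxy groups) before ring A rearomatises by proton loss; the closest known reaction is the hypervalent-iodine para coupling of phenols with tethered arenes to spirodienones, an intramolecular Friedel–Crafts-type ipso substitution. This 7-exo-trig attack closes the seven-membered ring and forms the C-4a–C-5 bond, and C-5 is not stereogenic because ring B is symmetric. The step needs carbon attack in preference to attack by the C-9 oxygen or the solvent and oxidation of ring B only, which the Et3Si ether on C-9, high dilution, the two equivalent activated ortho positions of ring A and the O–Si to O–I exchange at the phenol are expected to secure. Acid-induced dienone–phenol rearrangement should be avoided because only acetic acid is released at −20 °C and the mixture is quenched cold with aqueous NaHCO3.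

Step 5
Reactants: 10 (7R,9R)-2,3,3',4,5'-pentamethoxy-7-methyl-8-methylidene-9-(triethylsilyloxy)-6,7,8,9-tetrahydrospiro[benzo[7]annulene-5,1'-cyclohexa-2',5'-dien]-4'-one
Product: 11 (7R,9R)-9-hydroxy-2,3,3',4,5'-pentamethoxy-7-methyl-8-methylidene-6,7,8,9-tetrahydrospiro[benzo[7]annulene-5,1'-cyclohexa-2',5'-dien]-4'-one
Conditions: HF·pyridine, pyridine, THF, 0 °C
Reagents that add atoms: none
Why: Fluoride-mediated cleavage of the triethylsilyl ether under pyridine buffering should free the allylic alcohol without ionising the benzylic C–O bond or rearranging the dienone; no stereocentre is touched.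

Step 6
Reactants: 11 (7R,9R)-9-hydroxy-2,3,3',4,5'-pentamethoxy-7-methyl-8-methylidene-6,7,8,9-tetrahydrospiro[benzo[7]annulene-5,1'-cyclohexa-2',5'-dien]-4'-one
Product: 12 (7R,8S,9R)-9-hydroxy-2,3,3',4,5'-pentamethoxy-7,8-dimethyl-6,7,8,9-tetrahydrospiro[benzo[7]annulene-5,1'-cyclohexa-2',5'-dien]-4'-one
Conditions: H2 (1 atm), [Ir(cod)(PCy3)(py)]PF6 (3 mol %), CH2Cl2, 0 °C
Reagents that add atoms: none
Why: In this hydroxyl-directed homogeneous hydrogenation the cationic iridium catalyst binds the C-9 hydroxyl and the exocyclic alkene and should deliver H2 to C-8 from the hydroxyl face, placing the new methyl trans to the OH and trans to the C-7 methyl (8S), while the conjugated trisubstituted enol-ether double bonds of the dienone, which cannot chelate, are expected to react much more slowly.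

**Compound list**

1 | 4-hydroxy-3,5-dimethoxybenzaldehyde (syringaldehyde) | COc1cc(C=O)cc(OC)c1O | starting material
2 | ethyl 2-(triphenylphosphoranylidene)propanoate | CCOC(=O)C(C)=P(c1ccccc1)(c1ccccc1)c1ccccc1 | starting material
3 | ethyl (2E)-3-(4-hydroxy-3,5-dimethoxyphenyl)-2-methylprop-2-enoate | CCOC(=O)/C(C)=C/c1cc(OC)c(O)c(OC)c1 | intermediate
4 | ethyl (2R)-3-(4-hydroxy-3,5-dimethoxyphenyl)-2-methylpropanoate | CCOC(=O)[C@H](C)Cc1cc(OC)c(O)c(OC)c1 | intermediate
5 | (2R)-3-(4-hydroxy-3,5-dimethoxyphenyl)-2-methylpropanal | O=C[C@H](C)Cc1cc(OC)c(O)c(OC)c1 | intermediate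
6 | 4-[(2R)-2-methylbut-3-yn-1-yl]-2,6-dimethoxyphenol | C#C[C@H](C)Cc1cc(OC)c(O)c(OC)c1 | intermediate
7 | 3,4,5-trimethoxybenzaldehyde | COc1cc(C=O)cc(OC)c1OC | starting material
8 | trimethyl{2,6-dimethoxy-4-[(2R)-2-methylbut-3-yn-1-yl]phenoxy}silane | C#C[C@H](C)Cc1cc(OC)c(O[Si](C)(C)C)c(OC)c1 | intermediate
9 | triethyl{[(1R,3R)-4-[3,5-dimethoxy-4-(trimethylsilyloxy)phenyl]-3-methyl-2-methylidene-1-(3,4,5-trimethoxyphenyl)butyl]oxy}silane | C=C([C@H](C)Cc1cc(OC)c(O[Si](C)(C)C)c(OC)c1)[C@@H](O[Si](CC)(CC)CC)c1cc(OC)c(OC)c(OC)c1 | intermediate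
10 | (7R,9R)-2,3,3',4,5'-pentamethoxy-7-methyl-8-methylidene-9-(triethylsilyloxy)-6,7,8,9-tetrahydrospiro[benzo[7]annulene-5,1'-cyclohexa-2',5'-dien]-4'-one | COC1=CC2(C=C(OC)C1=O)C[C@@H](C)C(=C)[C@@H](O[Si](CC)(CC)CC)c1cc(OC)c(OC)c(OC)c12 | intermediate
11 | (7R,9R)-9-hydroxy-2,3,3',4,5'-pentamethoxy-7-methyl-8-methylidene-6,7,8,9-tetrahydrospiro[benzo[7]annulene-5,1'-cyclohexa-2',5'-dien]-4'-one | COC1=CC2(C=C(OC)C1=O)C[C@@H](C)C(=C)[C@@H](O)c1cc(OC)c(OC)c(OC)c12 | intermediate
12 | (7R,8S,9R)-9-hydroxy-2,3,3',4,5'-pentamethoxy-7,8-dimethyl-6,7,8,9-tetrahydrospiro[benzo[7]annulene-5,1'-cyclohexa-2',5'-dien]-4'-one | COC1=CC2(C=C(OC)C1=O)C[C@@H](C)[C@H](C)[C@@H](O)c1cc(OC)c(OC)c(OC)c12 | target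

**Step count and risks**

Total step count: 6. Longest linear sequence: 6 steps (from 1 to 12; aldehyde 7 enters at step 4).

Steps most likely to fail:

Step 4. The nickel stage may lose regio- or enantiocontrol (bond formation at the terminal alkyne carbon, addition to the wrong aldehyde face). The oxidative stage may be diverted by solvent capture of the phenoxonium ion or by quinone methide formation. The fallback makes the two bonds in separate operations. Starting from alkyne 6, Markovnikov hydroiodination with 9-iodo-9-borabicyclo[3.3.1]nonane followed by AcOH should give the vinyl iodide 4-[(2R)-3-iodo-2-methylbut-3-en-1-yl]-2,6-dimethoxyphenol F1. A catalytic asymmetric Nozaki–Hiyama–Kishi coupling of F1 with aldehyde 7 (CrCl2, NiCl2, Mn, Cp2ZrCl2, chiral oxazoline–sulfonamide ligand, MeCN) should give the allylic alcohol 4-[(2R)-3-[(R)-hydroxy(3,4,5-trimethoxyphenyl)methyl]-2-methylbut-3-en-1-yl]-2,6-dimethoxyphenol F2. Silylation of both hydroxyl groups (Et3SiOTf, 2,6-lutidine) should give the bis(triethylsilyl) ether F3. PhI(OAc)2 in CF3CH2OH, which removes the aryl silyl group, should then close the spiro ring and return to compound 10.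

Step 6. Hydrogen may also add to the enol-ether double bonds of the dienone, or the hydroxyl direction may be lost so that hydrogen enters from the less hindered face. The fallback replaces substrate direction by catalyst control on the silyl ether. Starting from 10, hydrogenation of the exocyclic alkene with a chiral iridium P,N catalyst ([Ir(cod){t-Bu-PHOX}]B[C6H3-3,5-(CF3)2]4, ligand antipode chosen for addition to the face that gives 8S) should give the saturated silyl ether (7R,8S,9R)-2,3,3',4,5'-pentamethoxy-7,8-dimethyl-9-(triethylsilyloxy)-6,7,8,9-tetrahydrospiro[benzo[7]annulene-5,1'-cyclohexa-2',5'-dien]-4'-one F4. HF·pyridine as in step 5 should then give target 12.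

Step 3. Aldehyde 5 may epimerise at its α-carbon under K2CO3/MeOH, or the ester may be over-reduced in the one-flask procedure. The fallback homologates without carbonate base. Starting from ester 4, i-Bu2AlH at −78 °C with isolation should give aldehyde 5. CBr4/PPh3 (Corey–Fuchs olefination) should give the dibromoalkene 4-[(2R)-4,4-dibromo-2-methylbut-3-en-1-yl]-2,6-dimethoxyphenol F5. n-BuLi (3.2 equiv, −78 °C) should convert F5 by the Fritsch–Buttenberg–Wiechell rearrangement into alkyne 6.

Further compounds
F1 | step 4 | 4-[(2R)-3-iodo-2-methylbut-3-en-1-yl]-2,6-dimethoxyphenol | C=C(I)[C@H](C)Cc1cc(OC)c(O)c(OC)c1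
F2 | step 4 | 4-[(2R)-3-[(R)-hydroxy(3,4,5-trimethoxyphenyl)methyl]-2-methylbut-3-en-1-yl]-2,6-dimethoxyphenol | C=C([C@H](C)Cc1cc(OC)c(O)c(OC)c1)[C@@H](O)c1cc(OC)c(OC)c(OC)c1
F3 | step 4 | triethyl{[(1R,3R)-4-[3,5-dimethoxy-4-(triethylsilyloxy)phenyl]-3-methyl-2-methylidene-1-(3,4,5-trimethoxyphenyl)butyl]oxy}silane | C=C([C@H](C)Cc1cc(OC)c(O[Si](CC)(CC)CC)c(OC)c1)[C@@H](O[Si](CC)(CC)CC)c1cc(OC)c(OC)c(OC)c1
F4 | step 6 | (7R,8S,9R)-2,3,3',4,5'-pentamethoxy-7,8-dimethyl-9-(triethylsilyloxy)-6,7,8,9-tetrahydrospiro[benzo[7]annulene-5,1'-cyclohexa-2',5'-dien]-4'-one | COC1=CC2(C=C(OC)C1=O)C[C@@H](C)[C@H](C)[C@@H](O[Si](CC)(CC)CC)c1cc(OC)c(OC)c(OC)c12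
F5 | step 3 | 4-[(2R)-4,4-dibromo-2-methylbut-3-en-1-yl]-2,6-dimethoxyphenol | BrC(Br)=C[C@H](C)Cc1cc(OC)c(O)c(OC)c1
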